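Ring A is the enolised 2-acylcyclohexane-1,3,5-trione: C1 ketone, C2 hexanoyl-bearing, C4 quaternary, C6 bridge-bearing. It is cut at C1-C2 and C5-C6, both Claisen bonds. The feature exploited is that two oxygens can each close a six-membered ring onto these acyl carbons: the hexanoyl oxygen onto C5, and the ring B phenol oxygen beside the CH2 bridge onto C1. Each half is therefore a latent lactone. The precursors are a pyran-2,4-dione (C2 to C5, the hexanoyl carbon, the C4 stereocentre) and a dihydrocoumarin (C1, C6, bridge, ring B). In one operation the dihydrocoumarin enolate opens the pyrandione (C5-C6), and the released diketonate opens the aryl lactone (C1-C2). This gives the target with no atom lost.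

Key step: step 8

Assumption: enolised tricarbonyl compounds are drawn as single tautomers, and the D-valine auxiliary with HMPA as lithium ligand is taken to give the (R)-keto ester of step 2; if the opposite sense is found, L-valine tert-butyl ester is used in the same steps.

Step 1
Reactants: 1 tert-butyl 2-methyl-3-oxobutanoate (racemic); 2 D-valine tert-butyl ester (free base, released from the commercial hydrochloride)
Product: 3 tert-butyl (2Z)-3-{[(2R)-1-tert-butoxy-3-methyl-1-oxobutan-2-yl]amino}-2-methylbut-2-enoate
Conditions: cat. BF3·OEt2, benzene, Dean-Stark, reflux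
Reagents that add atoms: none
Why: Acid-catalysed condensation of a β-keto ester with a primary amine under water removal (enamine formation) should give the hydrogen-bonded Z enamino ester, which erases the racemic centre of 1 and installs the chiral auxiliary.

Step 2
Reactants: 3 enamino ester; 4 prenyl bromide (1-bromo-3-methylbut-2-ene)
Product: 7 tert-butyl (2R)-2-acetyl-2,5-dimethylhex-4-enoate, via lithio enamine 5 (not isolated), via alkylated ketimine 6 (not isolated)
Conditions: LiN(iPr)2 (1.1 equiv), HMPA (1 equiv), toluene, -78 °C; 4, -78 to -40 °C; then 10% aq citric acid, THF, rt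
Reagents that add atoms: water, SMILES O
Why: In the tridentate lithium chelate 5 (enamine N, valine ester C=O, keto ester C=O) the isopropyl group and the tightly bound HMPA leave one face of the enamine carbon open, so SN2 alkylation by 4 should set the quaternary centre under auxiliary control (diastereoselective alkylation of a chiral lithio enamine), and mild acid hydrolysis of 6 frees 7 and the auxiliary.

Step 3
Reactants: 7 (R)-keto ester; 8 hexanoyl chloride
Product: 10 tert-butyl (2R)-2-methyl-2-(3-methylbut-2-en-1-yl)-3,5-dioxodecanoate, via lithium enolate 9 (not isolated)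
Conditions: LiN(SiMe3)2 (2.2 equiv), toluene/THF, -78 °C; 8 (1.1 equiv), -78 to -20 °C; 1 M HCl
Reagents that add atoms: none
Why: The acetyl CH3 is the only enolisable position of 7, so kinetic deprotonation and C-acylation by the acid chloride (crossed Claisen-type acylation of a ketone enolate) should give the 1,3-diketone, the second equivalent of base taking up its acidic proton, and the quaternary centre cannot epimerise.

Step 4
Reactants: 10 (R)-diketo ester
Product: 13 (3R)-3-methyl-3-(3-methylbut-2-en-1-yl)-6-pentyl-2H-pyran-2,4(3H)-dione, via bis(trimethylsilyl) derivative 11 (not isolated), via β-keto acid 12 (not isolated)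
Conditions: Me3SiOTf (2.5 equiv), 2,6-lutidine (3 equiv), CH2Cl2, 0 °C; cold pH 4 buffer wash; then DCC, CH2Cl2, 0 °C
Reagents that add atoms: none
Why: Me3SiOTf and 2,6-lutidine cleave the tert-butyl ester by silyl transfer and loss of isobutene without a protic acid that could add to the prenyl alkene, and carbodiimide activation of the cold acid 12 should let the enol oxygen on the pentyl-bearing carbon close the six-membered enol lactone (6-exo-trig lactonisation) faster than CO2 is lost.

Step 5
Reactants: 14 phloroglucinol; 8 hexanoyl chloride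
Product: 15 1-(2,4,6-trihydroxyphenyl)hexan-1-one
Conditions: AlCl3 (3.5 equiv), CH2Cl2/PhNO2, 40 °C; ice, aq HCl
Reagents that add atoms: none
Why: Friedel-Crafts acylation of the threefold symmetric, electron-rich arene should stop after one acylation because the chelated aryl ketone deactivates the ring.

Step 6
Reactants: 15 1-(2,4,6-trihydroxyphenyl)hexan-1-one
Product: 16 1-(2,6-dihydroxy-4-methoxyphenyl)hexan-1-one
Conditions: Me2SO4 (1.0 equiv), K2CO3 (1.0 equiv), acetone, reflux
Reagents that add atoms: dimethyl sulfate, SMILES COS(=O)(=O)OC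
Why: The 4-OH is the only hydroxyl not hydrogen-bonded to the ketone and is the most acidic one, so one equivalent of base and dimethyl sulfate should methylate it selectively (Williamson-type O-alkylation), which leaves a symmetric arene that has two equivalent free CH positions.

Step 7
Reactants: 16 1-(2,6-dihydroxy-4-methoxyphenyl)hexan-1-one; 17 Meldrum's acid
Product: 21 8-hexanoyl-7-hydroxy-5-methoxychroman-2-one, via methylene Meldrum's acid 18 (not isolated), via Michael adduct 19 (not isolated), via lactone acid 20 (not isolated)
Conditions: paraformaldehyde (1.0 equiv), cat. L-proline, MeCN, rt; then pyridine, 100 °C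
Reagents that add atoms: formaldehyde (as paraformaldehyde), SMILES C=O
Why: Knoevenagel condensation gives the strong Michael acceptor 18, either of the two equivalent arene CH positions of 16 adds to it (Yonemitsu-type three-component condensation), and on heating the only ortho hydroxyl opens the dioxanedione with loss of acetone and then CO2 (lactonisation and decarboxylation), so the regiochemistry of 21 is unambiguous.

Step 8
Reactants: 21 8-hexanoyl-7-hydroxy-5-methoxychroman-2-one; 13 (R)-pyran-2,4-dione
Product: 24 (4S)-2-hexanoyl-6-[(3-hexanoyl-2,4-dihydroxy-6-methoxyphenyl)methyl]-3,5-dihydroxy-4-methyl-4-(3-methylbut-2-en-1-yl)cyclohexa-2,5-dien-1-one (CNP0108719.1), via dilithium enolate 22 (not isolated), via ring-opened diketonate 23 (not isolated)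
Conditions: 21, LiN(SiMe3)2 (2.1 equiv), THF, -78 °C; then 13 in THF, -78 °C to rt; 1 M HCl, 0 °C
Reagents that add atoms: none
Why: Proposed new method: the first equivalent of LiN(SiMe3)2 makes the C7 phenoxide of 21, which turns the neighbouring aryl ketone into a vinylogous carboxylate, so the second equivalent should deprotonate the lactone CH2 to give 22; 22 adds to the lactone carbonyl of 13, the adduct collapses with loss of the stabilised 1,3-diketonate (C5-C6 bond made, hexanoyl group unveiled, 23), and the central carbon of that diketonate attacks the aryl lactone carbonyl and expels the aryloxide (C1-C2 bond made, ring B phenol unveiled). The closest known reaction types are the crossed Claisen acylation of an ester enolate by an enol lactone, the opening and reclosure of an enol lactone by a carbanion in the Fujimoto-Belleau reaction, and the biomimetic Claisen cyclisation of 3,5,7-trioxo esters to acylphloroglucinols; what is new is that two lactones are merged so that both acyl transfers run in one flask. Ring A closes by a 6-(enolexo)-exo-trig Dieckmann-type acylation while both heterocycles open. No lasting stereocentre is made: C4 is quaternary, cannot enolise and is carried unchanged from 13, and the C6 centre of 23 is erased by enolisation. The step needs acyl attack on 13 rather than addition at its ketone or at its pentyl-bearing enol carbon, which is secured because ketone addition is reversible, the enol carbon is fully substituted, and only the acyl adduct is drained by ring opening of the vinylogous anhydride. It also needs C-acylation rather than O-acylation or aldol closure in 23, which is secured by the aryloxide leaving group and by the product dianion, the most stabilised species on the manifold, since O-acyl isomers remain acyl donors and aldolates revert.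

Compound list
1 | tert-butyl 2-methyl-3-oxobutanoate | CC(=O)C(C)C(=O)OC(C)(C)C | starting material
2 | D-valine tert-butyl ester | CC(C)[C@@H](N)C(=O)OC(C)(C)C | starting material
3 | tert-butyl (2Z)-3-{[(2R)-1-tert-butoxy-3-methyl-1-oxobutan-2-yl]amino}-2-methylbut-2-enoate | C/C(N[C@H](C(C)C)C(=O)OC(C)(C)C)=C(C)/C(=O)OC(C)(C)C | intermediate
4 | prenyl bromide | CC(C)=CCBr | starting material
5 | lithio enamine of 3 | [Li+].CC(=C(C)C(=O)OC(C)(C)C)[N-][C@H](C(C)C)C(=O)OC(C)(C)C | intermediate
6 | tert-butyl (2R)-2-{N-[(2R)-1-tert-butoxy-3-methyl-1-oxobutan-2-yl]ethanimidoyl}-2,5-dimethylhex-4-enoate | CC(=N[C@H](C(C)C)C(=O)OC(C)(C)C)[C@@](C)(CC=C(C)C)C(=O)OC(C)(C)C | intermediate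
7 | tert-butyl (2R)-2-acetyl-2,5-dimethylhex-4-enoate | CC(=O)[C@@](C)(CC=C(C)C)C(=O)OC(C)(C)C | intermediate
8 | hexanoyl chloride | CCCCCC(=O)Cl | starting material
9 | lithium enolate of 7 | [Li+].C=C([O-])[C@@](C)(CC=C(C)C)C(=O)OC(C)(C)C | intermediate
10 | tert-butyl (2R)-2-methyl-2-(3-methylbut-2-en-1-yl)-3,5-dioxodecanoate | CCCCCC(=O)CC(=O)[C@@](C)(CC=C(C)C)C(=O)OC(C)(C)C | intermediate
11 | trimethylsilyl (2R)-2-methyl-2-(3-methylbut-2-en-1-yl)-3-oxo-5-(trimethylsilyloxy)dec-4-enoate | CCCCCC(O[Si](C)(C)C)=CC(=O)[C@@](C)(CC=C(C)C)C(=O)O[Si](C)(C)C | intermediate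
12 | (2R)-2-methyl-2-(3-methylbut-2-en-1-yl)-3,5-dioxodecanoic acid | CCCCCC(=O)CC(=O)[C@@](C)(CC=C(C)C)C(=O)O | intermediate
13 | (3R)-3-methyl-3-(3-methylbut-2-en-1-yl)-6-pentyl-2H-pyran-2,4(3H)-dione | CCCCCC1=CC(=O)[C@@](C)(CC=C(C)C)C(=O)O1 | intermediate
14 | phloroglucinol | Oc1cc(O)cc(O)c1 | starting material
15 | 1-(2,4,6-trihydroxyphenyl)hexan-1-one | CCCCCC(=O)c1c(O)cc(O)cc1O | intermediate
16 | 1-(2,6-dihydroxy-4-methoxyphenyl)hexan-1-one | CCCCCC(=O)c1c(O)cc(OC)cc1O | intermediate
17 | Meldrum's acid (2,2-dimethyl-1,3-dioxane-4,6-dione) | CC1(C)OC(=O)CC(=O)O1 | starting material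
18 | 2,2-dimethyl-5-methylidene-1,3-dioxane-4,6-dione | C=C1C(=O)OC(C)(C)OC1=O | intermediate
19 | 5-[(3-hexanoyl-2,4-dihydroxy-6-methoxyphenyl)methyl]-2,2-dimethyl-1,3-dioxane-4,6-dione | CCCCCC(=O)c1c(O)cc(OC)c(CC2C(=O)OC(C)(C)OC2=O)c1O | intermediate
20 | 8-hexanoyl-7-hydroxy-5-methoxy-2-oxochromane-3-carboxylic acid (racemic) | CCCCCC(=O)c1c(O)cc(OC)c2CC(C(=O)O)C(=O)Oc12 | intermediate
21 | 8-hexanoyl-7-hydroxy-5-methoxychroman-2-one | CCCCCC(=O)c1c(O)cc(OC)c2CCC(=O)Oc12 | intermediate
22 | dilithium 8-hexanoyl-5-methoxy-4H-chromene-2,7-diolate | [Li+].[Li+].CCCCCC(=O)c1c([O-])cc(OC)c2CC=C([O-])Oc12 | intermediate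
23 | dilithium salt of 8-hexanoyl-7-hydroxy-5-methoxy-3-[(2R)-2-methyl-2-(3-methylbut-2-en-1-yl)-3,5-dioxodecanoyl]chroman-2-one (epimers at the lactone C3) | [Li+].[Li+].CCCCCC([O-])=CC(=O)[C@@](C)(CC=C(C)C)C(=O)C1Cc2c(OC)cc([O-])c(C(=O)CCCCC)c2OC1=O | intermediate
24 | (4S)-2-hexanoyl-6-[(3-hexanoyl-2,4-dihydroxy-6-methoxyphenyl)methyl]-3,5-dihydroxy-4-methyl-4-(3-methylbut-2-en-1-yl)cyclohexa-2,5-dien-1-one | CCCCCC(=O)C1=C(O)[C@@](C)(CC=C(C)C)C(O)=C(Cc2c(OC)cc(O)c(C(=O)CCCCC)c2O)C1=O | target

Total step count: 8. Longest linear sequence: 5 steps (1, 2, 3, 4, 8). The second branch (5, 6, 7) joins at step 8.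

Steps most likely to fail

1. Step 8.
- What may go wrong: proton transfer from the pentyl CH2 of 13 to the basic enolate; enolisation of the aryl ketone of 21 in place of the lactone; conjugate attack on the vinylogous anhydride; self-condensation of the enolate.
- The fallback uses known chemistry, sets out from 13 and 16, and comes back at 24. The arene is left out of the enolate partner and the bridge is made last.
- Compound 13 is opened with an excess of the small lithium enolate of methyl acetate (LiN(iPr)2, THF, -78 °C, crossed Claisen acylation) to methyl (4R)-4-methyl-4-(3-methylbut-2-en-1-yl)-3,5,7-trioxododecanoate F1.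
- Mg(OMe)2 in MeOH closes F1 by the known Claisen cyclisation of 3,5,7-trioxo esters to (4S)-2-hexanoyl-3,5-dihydroxy-4-methyl-4-(3-methylbut-2-en-1-yl)cyclohexa-2,5-dien-1-one F2.
- F2, the more acidic partner, condenses with aqueous formaldehyde and mild base (Knoevenagel) to the exocyclic methylene trione F3. Arene 16 traps F3 by Michael addition, which is the standard way to methylene-bridged acylphloroglucinol dimers, and this gives 24.

2. Step 4.
- What may go wrong: loss of CO2 from the β-keto acid before ring closure, or rearrangement of the activated acid to an N-acylurea.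
- The fallback sets out from 1 and 4 and comes back at 13. It builds the ring first and the quaternary centre last, so no β-keto acid that carries a prenyl group is ever formed.
- The dianion of 1 (NaH, then n-BuLi, THF, 0 °C) is acylated at its terminal carbon with commercial methyl hexanoate to tert-butyl 2-methyl-3,5-dioxodecanoate F4.
- CF3CO2H and (CF3CO)2O close F4 to 4-hydroxy-3-methyl-6-pentyl-2H-pyran-2-one F5.
- C3-prenylation of F5 with 4 (Cs2CO3, cat. Pd(PPh3)4, THF) gives racemic 3-methyl-3-(3-methylbut-2-en-1-yl)-6-pentyl-2H-pyran-2,4(3H)-dione F6. Under these conditions O-prenyl isomers re-ionise and funnel to carbon.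
- Preparative chromatography of F6 on a chiral stationary phase delivers 13.

3. Step 7.
- What may go wrong: formaldehyde links two arenes to a methylene-bridged homodimer, or Meldrum's acid adds twice to formaldehyde, before the cross adduct forms.
- The fallback sets out from 16 and 17 and comes back at 20. It brings in the bridge carbon at the aldehyde level, so no free formaldehyde is present.
- Vilsmeier-Haack formylation of 16 (POCl3, DMF) gives 3-hexanoyl-2,4-dihydroxy-6-methoxybenzaldehyde F7.
- Knoevenagel condensation of F7 with 17 and spontaneous lactonisation (cat. piperidinium acetate, EtOH) gives 8-hexanoyl-7-hydroxy-5-methoxy-2-oxo-2H-chromene-3-carboxylic acid F8.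
- Hydrogenation of the activated C3-C4 alkene of F8 (H2, Pd/C, EtOAc) gives 20, which is decarboxylated in hot pyridine as in the main route.

Further compounds
F1 | step 8 | methyl (4R)-4-methyl-4-(3-methylbut-2-en-1-yl)-3,5,7-trioxododecanoate | COC(=O)CC(=O)[C@](C)(CC=C(C)C)C(=O)CC(=O)CCCCC
F2 | step 8 | (4S)-2-hexanoyl-3,5-dihydroxy-4-methyl-4-(3-methylbut-2-en-1-yl)cyclohexa-2,5-dien-1-one | CCCCCC(=O)C1=C(O)[C@@](C)(CC=C(C)C)C(O)=CC1=O
F3 | step 8 | exocyclic methylene trione from F2 and formaldehyde | CCCCCC(=O)C1=C(O)[C@@](C)(CC=C(C)C)C(=O)C(=C)C1=O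
F4 | step 4 | tert-butyl 2-methyl-3,5-dioxodecanoate | CCCCCC(=O)CC(=O)C(C)C(=O)OC(C)(C)C
F5 | step 4 | 4-hydroxy-3-methyl-6-pentyl-2H-pyran-2-one | CCCCCc1cc(O)c(C)c(=O)o1
F6 | step 4 | racemic 3-methyl-3-(3-methylbut-2-en-1-yl)-6-pentyl-2H-pyran-2,4(3H)-dione | CCCCCC1=CC(=O)C(C)(CC=C(C)C)C(=O)O1
F7 | step 7 | 3-hexanoyl-2,4-dihydroxy-6-methoxybenzaldehyde | CCCCCC(=O)c1c(O)cc(OC)c(C=O)c1O
F8 | step 7 | 8-hexanoyl-7-hydroxy-5-methoxy-2-oxo-2H-chromene-3-carboxylic acid | CCCCCC(=O)c1c(O)cc(OC)c2cc(C(=O)O)c(=O)oc12
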